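The quinone ring (numbered as in 5-methoxy-2-methyl-3-pentacosyl-1,4-benzoquinone) is cut into three acyclic pieces. An alkenyl(methoxy)carbene chromium complex supplies C1, C2 with its methyl and C3 with the pentacosyl chain. Methoxyacetylene supplies C5–OMe and C6–H, and one CO ligand supplies C4. A Dötz [3+2+1] benzannulation joins them in one operation, making C1–C6, C4–C5 and C3–C4, and oxidative work-up in the same flask gives the quinone. The step exploits the para pair of carbonyl carbons C1/C4, a dissonant 1,4-pattern met by carbene carbon plus CO. It also exploits the polarised C5(OMe)=C6(H) edge, whose ynol-ether origin fixes the orientation. The precursor is an acyclic organometallic.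

Key step: step 5

Remark: the side chain is read as unbranched pentacosyl (25 carbons). The target has no stereocentre, and the alkene geometry made in step 2 vanishes when both carbons enter the ring in step 5.

Step 1
Reactants: 1 1-hexacosanol
Product: 2 hexacosanal
Conditions: IBX (1.5 equiv), EtOAc, 80 °C; cool, filter
Reagents that add atoms: none
Why: IBX oxidation of a primary alcohol stops at the aldehyde, and hot EtOAc keeps the waxy C26 substrate in solution while the spent iodine reagent is filtered off; no stereocentre is involved.

Step 2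
Reactants: 2 hexacosanal; 3 ethyltriphenylphosphonium iodide
Product: 7 (Z)-2-iodooctacos-2-ene, via ethylidenetriphenylphosphorane 4 (not isolated), via (1-iodoethyl)triphenylphosphonium iodide 5 (not isolated), via (1-iodoethylidene)triphenylphosphorane 6 (not isolated)
Conditions: 3, n-BuLi, THF, 0 °C to rt; I2, −78 °C; NaN(SiMe3)2, −20 °C; 2 in warm THF, −20 °C to rt
Reagents that add atoms: iodine, [I][I]
Why: In this Stork–Zhao-type Wittig olefination the non-stabilised α-iodo ylide adds under kinetic control through the cis-oxaphosphetane, which should favour the Z-iodoalkene (iodine cis to the chain), a geometry that is erased in step 5.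

Step 3
Reactants: 7 (Z)-2-iodooctacos-2-ene; 8 chromium hexacarbonyl
Product: 11 pentacarbonyl[(2Z)-1-methoxy-2-methyloctacos-2-en-1-ylidene]chromium, via alkenyllithium 9 (not isolated), via lithium acylpentacarbonylchromate 10 (not isolated)
Conditions: t-BuLi (2 equiv), Et2O–THF, −78 to −40 °C; Cr(CO)6, −40 °C to rt; evaporate; MeOTf, CH2Cl2, 0 °C
Reagents that add atoms: methyl trifluoromethanesulfonate, COS(=O)(=O)C(F)(F)F
Why: This is the Fischer carbene synthesis, in which iodine–lithium exchange with retention, addition of the alkenyllithium to a CO ligand and O-methylation of the acylate by a hard methylating agent should give the alkenyl(methoxy)carbene complex.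

Step 4
Reactants: 12 chloroacetaldehyde dimethyl acetal
Product: 14 methoxyacetylene, via sodium methoxyacetylide 13 (not isolated)
Conditions: NaNH2 (3 equiv), liquid NH3, −33 °C; cold sat. aq. NaCl; distil into THF at −78 °C
Reagents that add atoms: none
Why: This is the classical alkoxyacetylene synthesis by double β-elimination (MeOH and HCl) from an α-chloro acetal, with the third equivalent of base holding the product as its acetylide until the aqueous quench releases the low-boiling alkyne.

Step 5
Reactants: 11 pentacarbonyl[(2Z)-1-methoxy-2-methyloctacos-2-en-1-ylidene]chromium; 14 methoxyacetylene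
Product: 17 5-methoxy-2-methyl-3-pentacosylcyclohexa-2,5-diene-1,4-dione (target), via Cr(CO)3-bound dienylketene 15 (not isolated), via Cr(CO)3-bound phenol 16 (not isolated)
Conditions: 14 (3 equiv), THF, 50 °C, sealed tube, argon; evaporate volatiles; (NH4)2Ce(NO3)6, THF–MeCN–H2O, 0 °C to rt
Reagents that add atoms: water, O
Why: Thermal loss of one CO from 11 opens a site for 14, whose insertion into the Cr=C bond gives a vinylcarbene, CO migration gives the dienylketene complex 15, and 6π electrocyclisation with tautomerisation gives the arene complex 16; (NH4)2Ce(NO3)6 then strips the metal and takes the 4-methoxyphenol to the quinone by two-electron oxidation, addition of water at C1 and loss of methanol. The closest known reaction type is the Dötz benzannulation of alkenyl Fischer carbene complexes with alkynes, 1-alkoxyalkynes included, followed by oxidative work-up. The single ring closes in a formal [3+2+1] mode, the last bond (C3–C4) by 6π electrocyclic closure of the ketene carbon onto the chain-bearing alkene carbon. No stereocentre is formed and the Z geometry of 11 is erased; an inward β-substituent should be tolerated, since β,β-disubstituted alkenyl complexes also cyclise. The step needs one alkyne orientation, and 14 secures it twice: its nucleophilic unsubstituted carbon bonds to the electrophilic carbene carbon (C1–C6), and the larger OMe terminus ends next to the CO-derived C4, the normal outcome for terminal alkynes. In the oxidation the para-quinone is expected over the ortho-quinone because the para methoxy-bearing carbon carries most of the positive charge of the oxidised phenol.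

Compound list
1 | 1-hexacosanol (unbranched C26 primary alcohol) | CCCCCCCCCCCCCCCCCCCCCCCCCCO | starting material
2 | hexacosanal | CCCCCCCCCCCCCCCCCCCCCCCCCC=O | intermediate
3 | ethyltriphenylphosphonium iodide | CC[P+](c1ccccc1)(c1ccccc1)c1ccccc1.[I-] | starting material
4 | ethylidenetriphenylphosphorane | CC=P(c1ccccc1)(c1ccccc1)c1ccccc1 | intermediate
5 | (1-iodoethyl)triphenylphosphonium iodide (racemic) | CC(I)[P+](c1ccccc1)(c1ccccc1)c1ccccc1.[I-] | intermediate
6 | (1-iodoethylidene)triphenylphosphorane | CC(I)=P(c1ccccc1)(c1ccccc1)c1ccccc1 | intermediate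
7 | (Z)-2-iodooctacos-2-ene (iodine cis to the C25 chain) | C/C(I)=C/CCCCCCCCCCCCCCCCCCCCCCCCC | intermediate
8 | chromium hexacarbonyl | O=C=[Cr](=C=O)(=C=O)(=C=O)(=C=O)=C=O | starting material
9 | (E)-octacos-2-en-2-yllithium (lithium cis to the chain) | C/C([Li])=C/CCCCCCCCCCCCCCCCCCCCCCCCC | intermediate
10 | lithium pentacarbonyl[(2Z)-2-methyl-1-oxidooctacos-2-en-1-ylidene]chromate | C/C(C([O-])=[Cr](=C=O)(=C=O)(=C=O)(=C=O)=C=O)=C/CCCCCCCCCCCCCCCCCCCCCCCCC.[Li+] | intermediate
11 | pentacarbonyl[(2Z)-1-methoxy-2-methyloctacos-2-en-1-ylidene]chromium | C/C(C(OC)=[Cr](=C=O)(=C=O)(=C=O)(=C=O)=C=O)=C/CCCCCCCCCCCCCCCCCCCCCCCCC | intermediate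
12 | chloroacetaldehyde dimethyl acetal (2-chloro-1,1-dimethoxyethane) | COC(CCl)OC | starting material
13 | sodium methoxyacetylide | [Na+].[C-]#COC | intermediate
14 | methoxyacetylene (methoxyethyne) | C#COC | intermediate
15 | tricarbonylchromium complex of (3E,5Z)-2,4-dimethoxy-5-methylhentriaconta-1,3,5-trien-1-one | O=C=C(OC)/C=C(/OC)\C(C)=C/CCCCCCCCCCCCCCCCCCCCCCCCC.O=C=[Cr](=C=O)=C=O | intermediate
16 | tricarbonylchromium complex of 4,6-dimethoxy-3-methyl-2-pentacosylphenol | COc1cc(OC)c(C)c(CCCCCCCCCCCCCCCCCCCCCCCCC)c1O.O=C=[Cr](=C=O)=C=O | intermediate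
17 | 5-methoxy-2-methyl-3-pentacosylcyclohexa-2,5-diene-1,4-dione | CCCCCCCCCCCCCCCCCCCCCCCCCC1=C(C)C(=O)C=C(OC)C1=O | target

Total step count: 5. Longest linear sequence: 4 (steps 1, 2, 3, 5).

Steps most likely to fail

**Step 5.**
- The electron-rich terminal alkyne may oligomerise on chromium.
- The cascade may also stall at the alkoxy-stabilised vinylcarbene, so that CO insertion is outrun by five-membered ring closure.
- The fallback is a metal-free pericyclic ring synthesis that sets out from 2 and 14 and comes back at 17.
- Aldehyde 2 would be homologated with dimethyl (1-diazo-2-oxopropyl)phosphonate and K2CO3 in MeOH–THF (Ohira–Bestmann) to heptacos-1-yne F1.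
- A [2+2] cycloaddition of F1 with chloro(methyl)ketene, generated from 2-chloropropanoyl chloride and Et3N, would give 4-chloro-4-methyl-3-pentacosylcyclobut-2-en-1-one F2.
- Zinc dust in AcOH–TMEDA–EtOH would remove the chlorine to give 4-methyl-3-pentacosylcyclobut-2-en-1-one F3.
- Heating F3 with 14 in toluene (sealed tube, 80 to 110 °C) should trigger the Danheiser benzannulation: 4π opening, [2+2] with the ynol ether, 4π opening and 6π closure. This gives 5-methoxy-2-methyl-3-pentacosylphenol F4.
- The free para position of F4 would be oxidised with (KSO3)2NO (Teuber oxidation) to 17.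

**Step 3.**
- Halogen–lithium exchange may stay incomplete because the waxy iodide precipitates in the cold.
- The alkenyllithium may be protonated, and the carbene complex may be air-oxidised during isolation.
- The fallback builds the alkene on a preformed carbene complex, sets out from 8 and 2, and comes back at 16.
- Complex 8 with EtLi and then MeOTf would give pentacarbonyl(1-methoxypropylidene)chromium F5.
- Aldol addition of F5 (n-BuLi, −78 °C) to 2 precomplexed with BF3·OEt2 would give pentacarbonyl(3-hydroxy-1-methoxy-2-methyloctacosylidene)chromium F6.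
- MsCl/Et3N would eliminate F6 to pentacarbonyl[(2E)-1-methoxy-2-methyloctacos-2-en-1-ylidene]chromium F7.
- Under the conditions of step 5, F7 and 14 should pass through the tricarbonylchromium complex of the (3E,5E)-dienylketene F8 and converge on 16.

**Step 2.**
- The ylide may lose iodine, which leads to plain ethylidenation.
- The aldehyde may be enolised, and conversion may be low because of poor solubility in the cold.
- The fallback replaces the Wittig step by a stereoselective cross-coupling, sets out from 2, and comes back at 9.
- CBr4/PPh3 (first stage of the Corey–Fuchs sequence) would give 1,1-dibromoheptacos-1-ene F9.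
- Negishi coupling with MeZnBr and PdCl2(DPEphos) should replace only the more reactive bromine trans to the chain and give (Z)-2-bromooctacos-2-ene F10.
- t-BuLi would convert F10 with retention into alkenyllithium 9.

Further compounds
F1 | step 5 | heptacos-1-yne | C#CCCCCCCCCCCCCCCCCCCCCCCCCC
F2 | step 5 | 4-chloro-4-methyl-3-pentacosylcyclobut-2-en-1-one (racemic) | O=C1C=C(CCCCCCCCCCCCCCCCCCCCCCCCC)C1(C)Cl
F3 | step 5 | 4-methyl-3-pentacosylcyclobut-2-en-1-one (racemic) | O=C1C=C(CCCCCCCCCCCCCCCCCCCCCCCCC)C1C
F4 | step 5 | 5-methoxy-2-methyl-3-pentacosylphenol | COc1cc(O)c(C)c(CCCCCCCCCCCCCCCCCCCCCCCCC)c1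
F5 | step 3 | pentacarbonyl(1-methoxypropylidene)chromium | CCC(OC)=[Cr](=C=O)(=C=O)(=C=O)(=C=O)=C=O
F6 | step 3 | pentacarbonyl(3-hydroxy-1-methoxy-2-methyloctacosylidene)chromium (mixture of diastereomers) | COC(C(C)C(O)CCCCCCCCCCCCCCCCCCCCCCCCC)=[Cr](=C=O)(=C=O)(=C=O)(=C=O)=C=O
F7 | step 3 | pentacarbonyl[(2E)-1-methoxy-2-methyloctacos-2-en-1-ylidene]chromium | C/C(C(OC)=[Cr](=C=O)(=C=O)(=C=O)(=C=O)=C=O)=C\CCCCCCCCCCCCCCCCCCCCCCCCC
F8 | step 3 | tricarbonylchromium complex of (3E,5E)-2,4-dimethoxy-5-methylhentriaconta-1,3,5-trien-1-one | O=C=C(OC)/C=C(/OC)\C(C)=C\CCCCCCCCCCCCCCCCCCCCCCCCC.O=C=[Cr](=C=O)=C=O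
F9 | step 2 | 1,1-dibromoheptacos-1-ene | BrC(Br)=CCCCCCCCCCCCCCCCCCCCCCCCCC
F10 | step 2 | (Z)-2-bromooctacos-2-ene | C/C(Br)=C/CCCCCCCCCCCCCCCCCCCCCCCCC
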